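**Plan**
- Key feature: in ring A (the δ-lactone) the spiro carbon carries a CH=CH–C(=O) arm and an O–CMe2 arm. Its other two bonds enter ring B, one to a CH2 and one to the methyl-bearing alkene carbon. Ring B is therefore the [4+2] adduct of a 2-silyloxy-3-substituted penta-1,3-diene and the exocyclic C=CH2 of a 5-methylene lactone.
- Cuts, in retrosynthetic order: C3(tetronate)–C(=CH2) of ring C; C3(tetronate)–angular carbon; angular carbon–CH3; spiro C–C(Me) together with CH2–CH2 of ring B; and CH2–C(Me)(CO2H) in the side chain of the diene.
- Forward order: ring A (Stille coupling, lactonisation); ring B (Diels–Alder, with the alkyne/ester side chain already on the diene); a temporary allylic δ-lactone; union with ring D (tetronic acid made separately); ring C last (Conia-ene).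
- Stereochemistry: the C(Me)(CO2H) centre comes from an asymmetric phase-transfer alkylation and the spiro carbon of ring A from a chiral boron Lewis acid. The angular carbon is set by attack anti to the O–CMe2 arm. C5 of ring D comes from (R)-lactate, and the spiro carbon of ring D is set by bonding anti to the 5-methyl group.

Key step: step 10

Assumption: the antipode named for the chiral catalyst of step 7 is taken to give the configuration drawn. The catalyst of step 10 is used as the enantiomer that delivers 17. Both catalysts are sold as either antipode, so a reversed sense of induction in step 7 is corrected by exchanging the antipode.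

**Step 1**
Reactants: 1 2-methylbut-3-yn-2-ol
Product: 2 2-methyl-3-(tributylstannyl)but-3-en-2-ol
Conditions: Bu3SnH, [Cp*RuCl]4 (1.5 mol %), CH2Cl2, rt
Reagents that add atoms: tributyltin hydride, CCCC[SnH](CCCC)CCCC
Why: Hydroxyl-directed ruthenium-catalysed hydrostannation delivers tin to the alkyne carbon next to the carbinol (Markovnikov sense), giving the 1,1-disubstituted vinylstannane that palladium-catalysed hydrostannation of this hindered propargylic alcohol would not give.

**Step 2**
Reactants: 2 2-methyl-3-(tributylstannyl)but-3-en-2-ol; 3 ethyl (Z)-3-iodoacrylate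
Product: 5 6,6-dimethyl-5-methylidene-5,6-dihydro-2H-pyran-2-one, via hydroxy dienoate 4 (not isolated)
Conditions: Pd(PPh3)4 (5 mol %), CuI (10 mol %), CsF, DMF, 45 °C; then CSA (cat.), toluene, 50 °C
Reagents that add atoms: none
Why: A Stille coupling accelerated by copper(I) and fluoride tolerates the hindered α-substituted vinylstannane and keeps the Z geometry of the iodoacrylate, so the tertiary hydroxyl lies next to the ester and closes ring A by transesterification, aided by the gem-dimethyl effect.

**Step 3**
Reactants: 6 methyl vinyl ketone; 7 acetaldehyde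
Product: 8 4-hydroxy-3-methylidenepentan-2-one (racemic)
Conditions: DABCO (15 mol %), 1,4-dioxane/H2O, 0 °C → rt
Reagents that add atoms: none
Why: This is a Morita–Baylis–Hillman reaction of an activated vinyl ketone with an unhindered aldehyde, and the racemic carbinol centre disappears in step 4.

**Step 4**
Reactants: 8 4-hydroxy-3-methylidenepentan-2-one
Product: 9 (3Z)-3-(bromomethyl)pent-3-en-2-one
Conditions: PBr3 (0.4 equiv), Et2O, 0 °C
Reagents that add atoms: phosphorus tribromide, BrP(Br)Br
Why: Allylic bromination with transposition (SN2′ type) of a Baylis–Hillman alcohol gives the conjugated trisubstituted alkene, in which the methyl group takes the position trans to the acetyl group (descriptor Z because of CH2Br).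

**Step 5**
Reactants: 10 2,2,5-trimethyl-1,3-dioxane-4,6-dione (methyl Meldrum's acid)
Product: 11 3-tert-butoxy-2-methyl-3-oxopropanoic acid (racemic)
Conditions: t-BuOH, reflux
Reagents that add atoms: tert-butanol, CC(C)(C)O
Why: Thermal alcoholysis of the dioxanedione opens the ring, releases acetone and stops at the half ester.

**Step 6**
Reactants: 11 3-tert-butoxy-2-methyl-3-oxopropanoic acid
Product: 12 1-benzhydryl 3-tert-butyl 2-methylpropanedioate (racemic, configurationally labile)
Conditions: Ph2CHBr, Et3N, MeCN, reflux
Reagents that add atoms: bromodiphenylmethane, BrC(c1ccccc1)c1ccccc1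
Why: Carboxylate O-alkylation with a reactive benzhydryl halide gives the mixed diester whose two bulky, different ester groups are what the chiral ion pair of step 7 requires.

**Step 7**
Reactants: 12 1-benzhydryl 3-tert-butyl 2-methylpropanedioate; 9 (3Z)-3-(bromomethyl)pent-3-en-2-one
Product: 13 1-benzhydryl 3-tert-butyl (2R)-2-[(2E)-2-acetylbut-2-en-1-yl]-2-methylpropanedioate
Conditions: (R,R)-3,4,5-trifluorophenyl-NAS bromide (N-spiro binaphthyl ammonium salt, 5 mol %), 50 % aq KOH, toluene, −40 °C
Reagents that add atoms: none
Why: In this asymmetric phase-transfer alkylation of a tert-butyl/benzhydryl α-methylmalonate with an allylic bromide, the enolate reacts inside a tight ion pair with the C2-symmetric ammonium cation, which shields one enolate face and sets the (R)-quaternary centre, while direct SN2 displacement at the primary carbon keeps the alkene geometry.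

**Step 8**
Reactants: 13 malonate enone
Product: 14 1-benzhydryl 3-tert-butyl (2R)-2-methyl-2-[(2E)-2-{1-[(triisopropylsilyl)oxy]ethenyl}but-2-en-1-yl]propanedioate
Conditions: TIPSOTf, Et3N, CH2Cl2, −78 → 0 °C
Reagents that add atoms: triisopropylsilyl trifluoromethanesulfonate, CC(C)[Si](OS(=O)(=O)C(F)(F)F)(C(C)C)C(C)C
Why: Soft enolisation of the methyl ketone with a silyl triflate and an amine removes an α′-proton and gives the cross-conjugated 2-silyloxydiene without touching the E-alkene or the quaternary centre.

**Step 9**
Reactants: 14 silyloxydiene malonate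
Product: 16 tert-butyl (2R,4E)-2-ethynyl-2-methyl-4-{1-[(triisopropylsilyl)oxy]ethenyl}hex-4-enoate, via formyl ester 15 (not isolated)
Conditions: DIBAL-H (1.1 equiv), CH2Cl2, −78 °C; MeOH; then K2CO3, dimethyl (1-diazo-2-oxopropyl)phosphonate, MeOH, 0 °C → rt
Reagents that add atoms: dimethyl (1-diazo-2-oxopropyl)phosphonate, CC(=O)C(=[N+]=[N-])P(=O)(OC)OC
Why: Partial DIBAL-H reduction takes the benzhydryl ester in preference to the tert-butyl ester, and the released non-enolisable aldehyde undergoes Ohira–Bestmann (Seyferth–Gilbert) homologation in the same flask with the quaternary centre untouched.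

**Step 10**
Reactants: 5 6,6-dimethyl-5-methylidene-5,6-dihydro-2H-pyran-2-one; 16 alkynyl silyloxydiene
Product: 17 tert-butyl (2R)-2-ethynyl-2-methyl-3-[(6R,7S)-1,1,7-trimethyl-3-oxo-9-(triisopropylsilyloxy)-2-oxaspiro[5.5]undeca-4,8-dien-8-yl]propanoate
Conditions: o-tolyl-oxazaborolidine from diphenylprolinol activated with Tf2NH (20 mol %, the catalyst enantiomer that gives the (R)-spiro centre), CH2Cl2, −78 → −40 °C
Reagents that add atoms: none
Why: Proposed new method: the boron Lewis acid binds the lactone carbonyl and lowers the LUMO of the whole dienoate, whose largest terminal coefficient lies on the exocyclic CH2, so a concerted but strongly asynchronous [4+2] addition starts with bonding between this CH2 and the nucleophilic CH2 terminus of the silyl dienol ether and ends with bonding between the disubstituted alkene carbon and the methyl-bearing diene terminus. The closest known reactions are Diels–Alder additions of 2-silyloxydienes to exocyclic methylene lactones and ketones giving spirocycles, and oxazaborolidinium-catalysed additions of 2-silyloxydienes to α,β-unsaturated esters and lactones; enantiocontrol at a γ,δ-alkene through a vinylogously bound carbonyl is the untested extension. Ring B, the six-membered carbocycle, is closed by intermolecular suprafacial [4+2] addition, and both new σ-bonds (spiro C–CHMe and CH2–CH2) are made in this step. The spiro centre (R) is set by the catalyst, whose aryl group should cover one face of the flat lactone, and the CHMe centre (S) follows from the E geometry of the diene with the flat CH=CH–C=O arm endo and the bulky O–CMe2 arm exo; this second centre is erased in step 11. Regioselectivity is secured because the silyloxy group (para rule) and the terminal methyl group (ortho rule) direct in the same sense, and site selectivity because the endocyclic cis-enoate alkene is a poorer, more hindered dienophile and the s-trans locked CH2=C–CH=CH unit of 5 cannot serve as a diene.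

**Step 11**
Reactants: 17 spiro silyl enol ether
Product: 18 tert-butyl (2R)-2-ethynyl-2-methyl-3-[(6R)-1,1,7-trimethyl-3,9-dioxo-2-oxaspiro[5.5]undeca-4,7-dien-8-yl]propanoate
Conditions: DDQ, 2,4,6-collidine, CH2Cl2, 0 °C → rt
Reagents that add atoms: none
Why: In this dehydrosilylation of a silyl enol ether with DDQ, hydride loss from the tertiary allylic C–H at the methyl-bearing carbon gives the more substituted silyloxyallyl cation (the side-chain CH2 is neopentyl and inductively deactivated), so desilylation places the alkene in the tetrasubstituted ring position and removes the CHMe stereocentre.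

**Step 12**
Reactants: 18 spiro enone
Product: 20 allylic δ-lactone between the side-chain carboxyl and the methylated ring-B carbon [(R) at the ring-A spiro carbon and (R) at C(Me)(ethynyl); either configuration at the O-bearing carbon], via tertiary allylic alcohol 19 (not isolated)
Conditions: MeLi, CeCl3, THF, −78 °C; H2O; then CSA (10 mol %), CH2Cl2, 0 °C → rt
Reagents that add atoms: methyllithium, [Li]C
Why: Organocerium 1,2-addition is faster at the enone carbonyl than at the ester or lactone and does not deprotonate the alkyne, and mild acid then ionises the tertiary allylic alcohol so that the neighbouring tert-butyl ester carbonyl captures the cation and sheds isobutene (cationic lactonisation); the carbinol configuration is irrelevant because step 15 passes through the same cation.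

**Step 13**
Reactants: 21 methyl (R)-lactate
Product: 22 methyl (2R)-2-acetoxypropanoate
Conditions: Ac2O, pyridine, DMAP (cat.), CH2Cl2, 0 °C → rt
Reagents that add atoms: acetic anhydride, CC(=O)OC(C)=O
Why: This is a standard O-acylation, which does not touch the stereocentre.

**Step 14**
Reactants: 22 methyl (2R)-2-acetoxypropanoate
Product: 23 (5R)-4-hydroxy-5-methylfuran-2(5H)-one [(R)-5-methyltetronic acid]
Conditions: LiHMDS (2.2 equiv), THF, −78 °C; aq HCl
Reagents that add atoms: none
Why: Dieckmann (intramolecular Claisen) condensation of the acetate enolate onto the lactate ester, run cold with a non-nucleophilic base, closes ring D (5-exo-trig) without loss of the (R)-centre.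

**Step 15**
Reactants: 20 allylic δ-lactone; 23 (R)-5-methyltetronic acid
Product: 24 (2R)-2-ethynyl-3-{(6R,9S)-9-[(5R)-4-hydroxy-5-methyl-2-oxo-2,5-dihydrofuran-3-yl]-1,1,7,9-tetramethyl-3-oxo-2-oxaspiro[5.5]undeca-4,7-dien-8-yl}-2-methylpropanoic acid
Conditions: Tf2NH (10 mol %), 23 in excess, CH2Cl2/HFIP, −20 °C → rt
Reagents that add atoms: none
Why: Proposed new method: protonation of the lactone carbonyl ionises the tertiary allylic C–O bond to a fully alkyl-substituted allyl cation that keeps the freed carboxyl group on its side chain, and the enol carbon C3 of 23 captures it at the terminus remote from the ring-A spiro carbon (the other terminus is neopentyl); O-alkylation, return to the lactone and proton loss to dienes are reversible under acid, whereas C–C bond formation is expected not to be, and the new quaternary centre (S) is set by pseudoaxial attack on the ring face that carries the flat CH=CH arm, anti to the O–CMe2 arm; the closest known reaction types are the acid-catalysed allylation of 1,3-dicarbonyl compounds with allylic alcohols or acetates and the Lewis acid-mediated α-tert-alkylation of silyl enol ethers.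

**Step 16**
Reactants: 24 alkynyl tetronic acid
Product: 25 penicianstinoid C
Conditions: Ph3PAuNTf2 (5 mol %), CH2Cl2, rt
Reagents that add atoms: none
Why: In this gold(I)-catalysed Conia-ene cycloisomerisation the enol carbon C3 adds to the internal carbon of the π-activated terminal alkyne (6-exo-dig, Markovnikov), protodeauration leaves the exocyclic methylene group and closes ring C, and the ring-D spiro centre (S) results from bonding on the tetronate face opposite the 5-methyl group.

**Compound list**
1 | 2-methylbut-3-yn-2-ol | C#CC(C)(C)O | starting material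
2 | 2-methyl-3-(tributylstannyl)but-3-en-2-ol | C=C([Sn](CCCC)(CCCC)CCCC)C(C)(C)O | intermediate
3 | ethyl (Z)-3-iodoacrylate | CCOC(=O)/C=C\I | starting material
4 | ethyl (2Z)-5-hydroxy-5-methyl-4-methylidenehex-2-enoate (not isolated) | CCOC(=O)/C=C\C(=C)C(C)(C)O | intermediate
5 | 6,6-dimethyl-5-methylidene-5,6-dihydro-2H-pyran-2-one | C=C1C=CC(=O)OC1(C)C | intermediate
6 | methyl vinyl ketone | C=CC(C)=O | starting material
7 | acetaldehyde | CC=O | starting material
8 | 4-hydroxy-3-methylidenepentan-2-one (racemic) | C=C(C(C)=O)C(C)O | intermediate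
9 | (3Z)-3-(bromomethyl)pent-3-en-2-one | C/C=C(\CBr)C(C)=O | intermediate
10 | 2,2,5-trimethyl-1,3-dioxane-4,6-dione | CC1C(=O)OC(C)(C)OC1=O | starting material
11 | 3-tert-butoxy-2-methyl-3-oxopropanoic acid (racemic) | CC(C(=O)O)C(=O)OC(C)(C)C | intermediate
12 | 1-benzhydryl 3-tert-butyl 2-methylpropanedioate (racemic) | CC(C(=O)OC(C)(C)C)C(=O)OC(c1ccccc1)c1ccccc1 | intermediate
13 | 1-benzhydryl 3-tert-butyl (2R)-2-[(2E)-2-acetylbut-2-en-1-yl]-2-methylpropanedioate | C/C=C(\C[C@](C)(C(=O)OC(c1ccccc1)c1ccccc1)C(=O)OC(C)(C)C)C(C)=O | intermediate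
14 | 1-benzhydryl 3-tert-butyl (2R)-2-methyl-2-[(2E)-2-{1-[(triisopropylsilyl)oxy]ethenyl}but-2-en-1-yl]propanedioate | C=C(O[Si](C(C)C)(C(C)C)C(C)C)/C(C[C@](C)(C(=O)OC(c1ccccc1)c1ccccc1)C(=O)OC(C)(C)C)=C/C | intermediate
15 | tert-butyl (2R,4E)-2-formyl-2-methyl-4-{1-[(triisopropylsilyl)oxy]ethenyl}hex-4-enoate (not isolated) | C=C(O[Si](C(C)C)(C(C)C)C(C)C)/C(C[C@](C)(C=O)C(=O)OC(C)(C)C)=C/C | intermediate
16 | tert-butyl (2R,4E)-2-ethynyl-2-methyl-4-{1-[(triisopropylsilyl)oxy]ethenyl}hex-4-enoate | C=C(O[Si](C(C)C)(C(C)C)C(C)C)/C(C[C@](C)(C#C)C(=O)OC(C)(C)C)=C/C | intermediate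
17 | tert-butyl (2R)-2-ethynyl-2-methyl-3-[(6R,7S)-1,1,7-trimethyl-3-oxo-9-(triisopropylsilyloxy)-2-oxaspiro[5.5]undeca-4,8-dien-8-yl]propanoate | C[C@H]1C(C[C@](C)(C#C)C(=O)OC(C)(C)C)=C(O[Si](C(C)C)(C(C)C)C(C)C)CC[C@@]12C=CC(=O)OC2(C)C | intermediate
18 | tert-butyl (2R)-2-ethynyl-2-methyl-3-[(6R)-1,1,7-trimethyl-3,9-dioxo-2-oxaspiro[5.5]undeca-4,7-dien-8-yl]propanoate | CC1=C(C[C@](C)(C#C)C(=O)OC(C)(C)C)C(=O)CC[C@@]12C=CC(=O)OC2(C)C | intermediate
19 | tert-butyl (2R)-2-ethynyl-3-[(6R)-9-hydroxy-1,1,7,9-tetramethyl-3-oxo-2-oxaspiro[5.5]undeca-4,7-dien-8-yl]-2-methylpropanoate, either carbinol epimer (not isolated) | CC1=C(C[C@](C)(C#C)C(=O)OC(C)(C)C)C(C)(O)CC[C@@]12C=CC(=O)OC2(C)C | intermediate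
20 | allylic δ-lactone of 19 (carboxyl O bound to the methylated ring-B carbon, tert-butyl group lost), either epimer at the O-bearing carbon | CC1=C2C[C@](C)(C#C)C(=O)OC2(C)CC[C@@]13C=CC(=O)OC3(C)C | intermediate
21 | methyl (R)-lactate | C[C@@H](O)C(=O)OC | starting material
22 | methyl (2R)-2-acetoxypropanoate | C[C@@H](OC(C)=O)C(=O)OC | intermediate
23 | (5R)-4-hydroxy-5-methylfuran-2(5H)-one | C[C@H]1OC(=O)C=C1O | intermediate
24 | (2R)-2-ethynyl-3-{(6R,9S)-9-[(5R)-4-hydroxy-5-methyl-2-oxo-2,5-dihydrofuran-3-yl]-1,1,7,9-tetramethyl-3-oxo-2-oxaspiro[5.5]undeca-4,7-dien-8-yl}-2-methylpropanoic acid | CC1=C(C[C@](C)(C#C)C(=O)O)[C@@](C)(C2=C(O)[C@@H](C)OC2=O)CC[C@@]13C=CC(=O)OC3(C)C | intermediate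
25 | penicianstinoid C | C=C1[C@](C)(C(=O)O)CC2=C(C)[C@]3(C=CC(=O)OC3(C)C)CC[C@]2(C)[C@@]12C(=O)O[C@H](C)C2=O | target

**Step count**
- Total: 16 steps.
- Longest linear sequence: 10 steps (3, 4, 7, 8, 9, 10, 11, 12, 15, 16; the branch through 5 and 6 is equally long).

**Steps most likely to fail**

First, step 10.
- What may go wrong: bond formation at the fully substituted alkene carbon next to CMe2 may be sluggish. The reaction may stop after the first C–C bond (1,6-Mukaiyama–Michael addition with silyl transfer). Facial discrimination may be weak because the catalyst is bound four atoms away from the reacting alkene.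
- Fallback: setting out from 5 and 16, the cycloaddition is run without a chiral catalyst (Me2AlCl, CH2Cl2, −40 °C, or heating in toluene), which is a known reaction type for 2-silyloxydienes and exocyclic methylene lactones. Because 16 is already a single enantiomer, addition to the two faces of 5 gives diastereomers, namely 17 and the spiro-epimeric adduct tert-butyl (2R)-2-ethynyl-2-methyl-3-[(6S,7R)-1,1,7-trimethyl-3-oxo-9-(triisopropylsilyloxy)-2-oxaspiro[5.5]undeca-4,8-dien-8-yl]propanoate F1. The mixture is oxidised as in step 11 to 18 and the spiro-epimeric enone tert-butyl (2R)-2-ethynyl-2-methyl-3-[(6S)-1,1,7-trimethyl-3,9-dioxo-2-oxaspiro[5.5]undeca-4,7-dien-8-yl]propanoate F2. These differ only at the spiro carbon and are separated by chromatography or crystallisation. The route is rejoined at 18.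

Second, step 15.
- What may go wrong: the cation may lose a proton to give dienes, may return to the lactone faster than it is captured, may be taken by the enol oxygen, or may be attacked from both ring faces.
- Fallback: setting out from 20, the cation is intercepted by a smaller and much stronger π-nucleophile, 1,1-bis(trimethylsilyloxy)ethene (ZnCl2 or TMSOTf cat., CH2Cl2, −78 → 0 °C). This is the known Lewis acid-mediated α-tert-alkylation of a silyl ketene acetal. After aqueous work-up it gives the diacid (2R)-3-[(6R,9R)-9-(carboxymethyl)-1,1,7,9-tetramethyl-3-oxo-2-oxaspiro[5.5]undeca-4,7-dien-8-yl]-2-ethynyl-2-methylpropanoic acid F3. Steglich esterification (EDC, DMAP) of its unhindered CH2CO2H group with methyl (R)-lactate 21 gives the acyloxy ester (2R)-2-ethynyl-3-[(6R,9R)-9-(2-{[(2R)-1-methoxy-1-oxopropan-2-yl]oxy}-2-oxoethyl)-1,1,7,9-tetramethyl-3-oxo-2-oxaspiro[5.5]undeca-4,7-dien-8-yl]-2-methylpropanoic acid F4. Lacey–Dieckmann cyclisation (LiHMDS, THF, −78 °C) then builds ring D on the quaternary carbon, and the route is rejoined at 24.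

Third, step 16.
- What may go wrong: the 6-exo closure between two fully substituted carbons may be slow. The activated alkyne may be diverted by the carboxyl group or by the ring-B alkene. The remote 5-methyl group may give too little facial bias.
- Fallback: setting out from 24, ring C is closed by a radical route instead of π-acid activation. Mn(OAc)3 (2 equiv) in EtOH/AcOH oxidises the tetronic acid to its C3 radical, which adds 6-exo-dig to the alkyne, and the vinyl radical takes a hydrogen atom from ethanol. This leads directly to 25 and makes no new compound (F0).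

**Further compounds**
F1 | step 10 | tert-butyl (2R)-2-ethynyl-2-methyl-3-[(6S,7R)-1,1,7-trimethyl-3-oxo-9-(triisopropylsilyloxy)-2-oxaspiro[5.5]undeca-4,8-dien-8-yl]propanoate | C[C@@H]1C(C[C@](C)(C#C)C(=O)OC(C)(C)C)=C(O[Si](C(C)C)(C(C)C)C(C)C)CC[C@]12C=CC(=O)OC2(C)C
F2 | step 10 | tert-butyl (2R)-2-ethynyl-2-methyl-3-[(6S)-1,1,7-trimethyl-3,9-dioxo-2-oxaspiro[5.5]undeca-4,7-dien-8-yl]propanoate | CC1=C(C[C@](C)(C#C)C(=O)OC(C)(C)C)C(=O)CC[C@]12C=CC(=O)OC2(C)C
F3 | step 15 | (2R)-3-[(6R,9R)-9-(carboxymethyl)-1,1,7,9-tetramethyl-3-oxo-2-oxaspiro[5.5]undeca-4,7-dien-8-yl]-2-ethynyl-2-methylpropanoic acid | CC1=C(C[C@](C)(C#C)C(=O)O)[C@@](C)(CC(=O)O)CC[C@@]13C=CC(=O)OC3(C)C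
F4 | step 15 | (2R)-2-ethynyl-3-[(6R,9R)-9-(2-{[(2R)-1-methoxy-1-oxopropan-2-yl]oxy}-2-oxoethyl)-1,1,7,9-tetramethyl-3-oxo-2-oxaspiro[5.5]undeca-4,7-dien-8-yl]-2-methylpropanoic acid | CC1=C(C[C@](C)(C#C)C(=O)O)[C@@](C)(CC(=O)O[C@H](C)C(=O)OC)CC[C@@]13C=CC(=O)OC3(C)C
F0 | step 16 | none | none
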